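**Retrosynthetic overview**

- The plan turns on the terminal oxirane O–C8–C9 (thymol numbering, C7 = ArCH2O, C10 = CH2O-acyl). C8 is fully substituted (aryl, C10, C9, O), so it can be traced back to the carbonyl carbon of an aryl ketone, with C9 added last as a methylene unit.
- Key disconnection: the C8–C9 and O–C9 bonds, formed together by ligand-controlled methylene transfer from dimethyloxosulfonium methylide to a 1-aryl-2-silyloxyethanone (PMB on the phenol, TBS on O7 and O10).
- The ketone comes from the C8–aryl bond: an aryllithium (Br/Li exchange on protected 4-bromo-3-hydroxybenzyl alcohol) is acylated by the Weinreb amide of O-TBS glycolic acid.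
- End game: desilylation, twofold esterification with (R)-2-methylbutanoic acid, then PMB removal and angeloylation of the phenol last, because the angelate is the most labile ester.
- Ring order: the benzene ring is bought; the oxirane is the only ring formed, in the key step.

Key step: step 7

Assumption: the facial sense of the lanthanum–lithium binaphthoxide catalyst with aryl methyl ketones is taken to hold with CH2OTBS in the place of CH3, which calls for the (R)-binaphthol-derived complex; if a pilot run shows the opposite sense, the (S)-ligand is used with no other change.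

Remark on descriptors: the spatial arrangement at C8 is the same from 11 to 18; the descriptor reads S only in diol 12 (and in F6), because a free CH2OH ranks below the oxirane CH2 whereas CH2OSi and CH2O-acyl rank above it.

**Route**

Step 1
Reactants: 1 methyl 4-bromo-3-hydroxybenzoate
Product: 2 methyl 4-bromo-3-[(4-methoxybenzyl)oxy]benzoate
Conditions: 4-methoxybenzyl chloride, K2CO3, n-Bu4NI (cat.), DMF, 50 °C
Reagents that add atoms: 4-methoxybenzyl chloride, COc1ccc(CCl)cc1
Why: Williamson ether synthesis, in which the potassium phenoxide displaces chloride from the benzylic halide while the methyl ester and aryl bromide stay untouched.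

Step 2
Reactants: 2 methyl 4-bromo-3-[(4-methoxybenzyl)oxy]benzoate
Product: 3 {4-bromo-3-[(4-methoxybenzyl)oxy]phenyl}methanol
Conditions: i-Bu2AlH (2.5 equiv), CH2Cl2, −78 → 0 °C; aq. potassium sodium tartrate
Reagents that add atoms: none
Why: Hydride reduction of the ester to the primary alcohol with i-Bu2AlH, which at low temperature should leave the aryl bromide and the benzyl-type ether intact.

Step 3
Reactants: 3 {4-bromo-3-[(4-methoxybenzyl)oxy]phenyl}methanol
Product: 4 tert-butyl({4-bromo-3-[(4-methoxybenzyl)oxy]benzyl}oxy)dimethylsilane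
Conditions: TBSCl, imidazole, DMF, rt
Reagents that add atoms: tert-butyldimethylsilyl chloride, CC(C)(C)[Si](C)(C)Cl
Why: Imidazole-promoted silylation of an unhindered primary alcohol, giving a silyl ether that is stable to organolithium reagents and to the ylide used later.

Step 4
Reactants: 5 methyl glycolate
Product: 6 methyl 2-[(tert-butyldimethylsilyl)oxy]acetate
Conditions: TBSCl, imidazole, CH2Cl2, 0 °C → rt
Reagents that add atoms: tert-butyldimethylsilyl chloride, CC(C)(C)[Si](C)(C)Cl
Why: Imidazole-promoted silylation of the primary hydroxyl group, the methyl ester being inert under these conditions.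

Step 5
Reactants: 6 methyl 2-[(tert-butyldimethylsilyl)oxy]acetate
Product: 7 2-[(tert-butyldimethylsilyl)oxy]-N-methoxy-N-methylacetamide
Conditions: MeNH(OMe)·HCl (1.5 equiv), i-PrMgCl (3 equiv), THF, −20 → 0 °C
Reagents that add atoms: N,O-dimethylhydroxylamine hydrochloride, CNOC.Cl
Why: Weinreb amide formation by aminolysis of the ester with the chloromagnesium amide of N,O-dimethylhydroxylamine, which the silyl ether should tolerate.

Step 6
Reactants: 4 tert-butyl({4-bromo-3-[(4-methoxybenzyl)oxy]benzyl}oxy)dimethylsilane; 7 2-[(tert-butyldimethylsilyl)oxy]-N-methoxy-N-methylacetamide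
Product: 9 2-[(tert-butyldimethylsilyl)oxy]-1-{4-[(tert-butyldimethylsilyloxy)methyl]-2-[(4-methoxybenzyl)oxy]phenyl}ethan-1-one, via aryllithium 8 (not isolated)
Conditions: n-BuLi (1.05 equiv), THF, −78 °C; then 7, −78 → −20 °C; aq. NH4Cl
Reagents that add atoms: none
Why: Bromine–lithium exchange followed by the Weinreb ketone synthesis, in which the chelated N-methoxy tetrahedral adduct resists a second addition and releases the aryl ketone (C8–aryl bond) only on work-up.

Step 7
Reactants: 9 2-[(tert-butyldimethylsilyl)oxy]-1-{4-[(tert-butyldimethylsilyloxy)methyl]-2-[(4-methoxybenzyl)oxy]phenyl}ethan-1-one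
Product: 11 tert-butyl{[(2R)-2-{4-[(tert-butyldimethylsilyloxy)methyl]-2-[(4-methoxybenzyl)oxy]phenyl}oxiran-2-yl]methoxy}dimethylsilane, via dimethyloxosulfonium methylide 10 (not isolated)
Conditions: Me3S(O)Cl, NaH, THF, reflux, filtered (gives 10, 1.2 equiv); LaLi3[(R)-binaphthoxide]3 (10 mol %, from La(O-i-Pr)3, (R)-1,1'-bi-2-naphthol, n-BuLi), [2,4,6-(MeO)3C6H2]3P=O (10 mol %), MS 5 Å, THF, rt
Reagents that add atoms: trimethylsulfoxonium chloride, C[S+](C)(C)=O.[Cl-]
Why: The lanthanum centre of the catalyst binds the carbonyl oxygen of 9 while a lithium binaphthoxide site holds ylide 10, whose carbanionic carbon adds to C8 (new C8–C9 bond) to give a betaine, and the C8 alkoxide then expels dimethyl sulfoxide from C9 (new O–C9 bond). The closest known reaction is the catalytic enantioselective Corey–Chaykovsky epoxidation of aryl and alkyl methyl ketones with this lanthanum–lithium binaphthoxide and a triarylphosphine oxide additive, applied here to an ortho-alkoxyaryl ketone that carries CH2OTBS in place of CH3. The oxirane (O, C8, C9) closes in 3-exo-tet mode. C8, the only new stereocentre, is fixed in the C–C bond-forming addition by the antipode of the binaphthoxide ligand, assisted by the bulky phosphine oxide, and since 9 has no stereocentre there is no substrate bias to overcome. The step needs enantioface selection at the carbonyl and a single methylene transfer to the ketone only: the size difference between the twisted ortho-substituted aryl flank and the CH2OTBS flank, the poorly coordinating silyl ether (no competing chelate) and the use of about 1.2 equiv of ylide at room temperature (no onward ring expansion to an oxetane) should secure both.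

Step 8
Reactants: 11 tert-butyl{[(2R)-2-{4-[(tert-butyldimethylsilyloxy)methyl]-2-[(4-methoxybenzyl)oxy]phenyl}oxiran-2-yl]methoxy}dimethylsilane
Product: 12 [(2S)-2-{4-(hydroxymethyl)-2-[(4-methoxybenzyl)oxy]phenyl}oxiran-2-yl]methanol
Conditions: n-Bu4NF (2.4 equiv), THF, 0 °C; pH 7 buffer (NaH2PO4/Na2HPO4)
Reagents that add atoms: none
Why: Fluoride-induced desilylation of both primary silyl ethers under non-acidic conditions that the oxirane and the PMB ether should survive; a Payne rearrangement of the C10 alkoxide, should it occur, is degenerate and returns the same enantiomer because inversion at C8 is coupled to exchange of C9 and C10.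

Step 9
Reactants: 12 [(2S)-2-{4-(hydroxymethyl)-2-[(4-methoxybenzyl)oxy]phenyl}oxiran-2-yl]methanol; 13 (R)-2-methylbutanoic acid
Product: 14 {(2R)-2-[2-[(4-methoxybenzyl)oxy]-4-({[(2R)-2-methylbutanoyl]oxy}methyl)phenyl]oxiran-2-yl}methyl (2R)-2-methylbutanoate
Conditions: 13 (2.6 equiv), DCC (2.8 equiv), DMAP (0.3 equiv), CH2Cl2, 0 °C → rt
Reagents that add atoms: (R)-2-methylbutanoic acid (second molecule of 13), CC[C@@H](C)C(=O)O
Why: Steglich esterification of both primary alcohols, each taking up one molecule of 13, in which DMAP buffers the carboxylic acid so that the acid-sensitive oxirane should survive, and the α-stereocentre of the acid, not involved in bond formation, should be carried over unchanged.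

Step 10
Reactants: 15 angelic acid [(Z)-2-methylbut-2-enoic acid]
Product: 16 angelic anhydride [(Z)-2-methylbut-2-enoic anhydride]
Conditions: 15 (2.0 equiv), DCC (1.0 equiv), CH2Cl2, 0 °C → rt; filtration
Reagents that add atoms: angelic acid (second molecule of 15), C/C=C(/C)C(=O)O
Why: Carbodiimide-mediated dehydration of two molecules of 15, in which the O-acylisourea of one acid molecule is acylated by the second to give the symmetrical anhydride and N,N'-dicyclohexylurea, run without amine base or nucleophilic catalyst so that the Z-alkene should be retained.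

Step 11
Reactants: 14 {(2R)-2-[2-[(4-methoxybenzyl)oxy]-4-({[(2R)-2-methylbutanoyl]oxy}methyl)phenyl]oxiran-2-yl}methyl (2R)-2-methylbutanoate
Product: 17 {(2R)-2-[2-hydroxy-4-({[(2R)-2-methylbutanoyl]oxy}methyl)phenyl]oxiran-2-yl}methyl (2R)-2-methylbutanoate
Conditions: DDQ (1.5 equiv), CH2Cl2/pH 7 buffer (NaH2PO4/Na2HPO4) 10:1, 0 °C; cold aq. NaHCO3 wash; used at once
Reagents that add atoms: none
Why: Oxidative cleavage of the 4-methoxybenzyl ether by DDQ (hydride abstraction to an oxocarbenium ion that water hydrolyses), with the buffer taking up the acidic hydroquinone so that the oxirane and both esters should survive, and with 17 carried on without storage because a phenol next to C8 can open the oxirane.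

Step 12
Reactants: 17 {(2R)-2-[2-hydroxy-4-({[(2R)-2-methylbutanoyl]oxy}methyl)phenyl]oxiran-2-yl}methyl (2R)-2-methylbutanoate; 16 angelic anhydride
Product: 18 CNP0166772.1 [5-({[(2R)-2-methylbutanoyl]oxy}methyl)-2-[(2R)-2-({[(2R)-2-methylbutanoyl]oxy}methyl)oxiran-2-yl]phenyl (Z)-2-methylbut-2-enoate]
Conditions: 16 (2 equiv), then Cs2CO3 (1.5 equiv), MeCN, 0 °C
Reagents that add atoms: none
Why: Base-mediated O-acylation of the caesium phenoxide by the symmetrical anhydride without a nucleophilic amine catalyst, conditions under which angelates should not isomerise to tiglates, and with the anhydride present in excess before the base is added the phenoxide should be acylated faster than it can attack the neighbouring oxirane.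

**Compound list**

1 | methyl 4-bromo-3-hydroxybenzoate | COC(=O)c1ccc(Br)c(O)c1 | starting material
2 | methyl 4-bromo-3-[(4-methoxybenzyl)oxy]benzoate | COC(=O)c1ccc(Br)c(OCc2ccc(OC)cc2)c1 | intermediate
3 | {4-bromo-3-[(4-methoxybenzyl)oxy]phenyl}methanol | COc1ccc(COc2cc(CO)ccc2Br)cc1 | intermediate
4 | tert-butyl({4-bromo-3-[(4-methoxybenzyl)oxy]benzyl}oxy)dimethylsilane | COc1ccc(COc2cc(CO[Si](C)(C)C(C)(C)C)ccc2Br)cc1 | intermediate
5 | methyl glycolate | COC(=O)CO | starting material
6 | methyl 2-[(tert-butyldimethylsilyl)oxy]acetate | COC(=O)CO[Si](C)(C)C(C)(C)C | intermediate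
7 | 2-[(tert-butyldimethylsilyl)oxy]-N-methoxy-N-methylacetamide | CON(C)C(=O)CO[Si](C)(C)C(C)(C)C | intermediate
8 | {4-[(tert-butyldimethylsilyloxy)methyl]-2-[(4-methoxybenzyl)oxy]phenyl}lithium (aryllithium, formed in the flask) | COc1ccc(COc2cc(CO[Si](C)(C)C(C)(C)C)ccc2[Li])cc1 | intermediate
9 | 2-[(tert-butyldimethylsilyl)oxy]-1-{4-[(tert-butyldimethylsilyloxy)methyl]-2-[(4-methoxybenzyl)oxy]phenyl}ethan-1-one | COc1ccc(COc2cc(CO[Si](C)(C)C(C)(C)C)ccc2C(=O)CO[Si](C)(C)C(C)(C)C)cc1 | intermediate
10 | dimethyloxosulfonium methylide (formed in the flask) | CS(C)(=O)=C | intermediate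
11 | tert-butyl{[(2R)-2-{4-[(tert-butyldimethylsilyloxy)methyl]-2-[(4-methoxybenzyl)oxy]phenyl}oxiran-2-yl]methoxy}dimethylsilane | COc1ccc(COc2cc(CO[Si](C)(C)C(C)(C)C)ccc2[C@]3(CO[Si](C)(C)C(C)(C)C)CO3)cc1 | intermediate
12 | [(2S)-2-{4-(hydroxymethyl)-2-[(4-methoxybenzyl)oxy]phenyl}oxiran-2-yl]methanol | COc1ccc(COc2cc(CO)ccc2[C@]3(CO)CO3)cc1 | intermediate
13 | (R)-2-methylbutanoic acid | CC[C@@H](C)C(=O)O | starting material
14 | {(2R)-2-[2-[(4-methoxybenzyl)oxy]-4-({[(2R)-2-methylbutanoyl]oxy}methyl)phenyl]oxiran-2-yl}methyl (2R)-2-methylbutanoate | COc1ccc(COc2cc(COC(=O)[C@H](C)CC)ccc2[C@]3(COC(=O)[C@H](C)CC)CO3)cc1 | intermediate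
15 | angelic acid [(Z)-2-methylbut-2-enoic acid] | C/C=C(/C)C(=O)O | starting material
16 | angelic anhydride [(Z)-2-methylbut-2-enoic anhydride] | C/C=C(/C)C(=O)OC(=O)/C(C)=C\C | intermediate
17 | {(2R)-2-[2-hydroxy-4-({[(2R)-2-methylbutanoyl]oxy}methyl)phenyl]oxiran-2-yl}methyl (2R)-2-methylbutanoate | Oc1cc(COC(=O)[C@H](C)CC)ccc1[C@]1(COC(=O)[C@H](C)CC)CO1 | intermediate
18 | CNP0166772.1 [5-({[(2R)-2-methylbutanoyl]oxy}methyl)-2-[(2R)-2-({[(2R)-2-methylbutanoyl]oxy}methyl)oxiran-2-yl]phenyl (Z)-2-methylbut-2-enoate] | C/C=C(/C)C(=O)Oc1cc(COC(=O)[C@H](C)CC)ccc1[C@]1(COC(=O)[C@H](C)CC)CO1 | target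

**Step count**

Total: 12 steps. Longest linear sequence: 9 steps (steps 1, 2, 3, 6, 7, 8, 9, 11, 12 from compound 1).

**Steps most likely to fail, with fallbacks**

Risk at step 7 (methylene transfer). The ortho-alkoxyaryl ketone is hindered and electron-rich, so addition of the ylide may be slow. The catalyst may also discriminate poorly between the aryl and the CH2OTBS flank, which would lower the enantiomeric purity at C8. A second ylide equivalent could expand the oxirane to an oxetane. Fallback for step 7: it sets out from 9 and moves the stereo-determining event to a hydroxyl-directed epoxidation. Wittig methylenation of 9 (Ph3PCH3Br, KO-t-Bu, THF, 0 °C → rt) should give tert-butyl{[2-{4-[(tert-butyldimethylsilyloxy)methyl]-2-[(4-methoxybenzyl)oxy]phenyl}prop-2-en-1-yl]oxy}dimethylsilane F1. n-Bu4NF in THF should then give 2-{4-(hydroxymethyl)-2-[(4-methoxybenzyl)oxy]phenyl}prop-2-en-1-ol F2. Sharpless asymmetric epoxidation of this 2-aryl allylic alcohol (Ti(O-i-Pr)4 0.2 equiv, L-(+)-diisopropyl tartrate 0.25 equiv, t-BuOOH, MS 4 Å, CH2Cl2, −20 °C) should deliver oxygen to the face that gives the (S)-epoxy diol, by the same facial rule that turns 2-methylallyl alcohol into (S)-2-methylglycidol. The benzylic C7 hydroxyl is not allylic and should stay a spectator. The fallback comes back to the route at 12.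

Risk at step 11 (PMB removal). Oxidative cleavage of an aryl 4-methoxybenzyl ether can be slow, and during the reaction or isolation the hydroquinone by-product or the freed ortho-phenol may open the oxirane. Fallback for step 11: it sets out from 9 and exchanges the phenol protecting group before the oxirane exists, so that the phenol is later freed under anhydrous, non-acidic conditions and acylated in the same flask. DDQ in CH2Cl2/H2O on 9 should give 2-[(tert-butyldimethylsilyl)oxy]-1-{4-[(tert-butyldimethylsilyloxy)methyl]-2-hydroxyphenyl}ethan-1-one F3. Allyl bromide and K2CO3 in DMF should give 1-{2-(allyloxy)-4-[(tert-butyldimethylsilyloxy)methyl]phenyl}-2-[(tert-butyldimethylsilyl)oxy]ethan-1-one F4. The methylene transfer under the conditions of step 7 should give {[(2R)-2-{2-(allyloxy)-4-[(tert-butyldimethylsilyloxy)methyl]phenyl}oxiran-2-yl]methoxy}(tert-butyl)dimethylsilane F5. n-Bu4NF should give {(2S)-2-[2-(allyloxy)-4-(hydroxymethyl)phenyl]oxiran-2-yl}methanol F6. Steglich esterification with 13 should give {(2R)-2-[2-(allyloxy)-4-({[(2R)-2-methylbutanoyl]oxy}methyl)phenyl]oxiran-2-yl}methyl (2R)-2-methylbutanoate F7. Deallylation of F7 with Pd(PPh3)4 (5 mol %) and morpholine (1.1 equiv) in THF at rt (allyl transfer through a π-allyl complex of divalent palladium) should free the phenol 17, which is not isolated. Addition of 16 (3 equiv, the excess taking up any residual amine) and Cs2CO3 to the same flask brings the fallback back to the route at 18.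

Risk at step 12 (angeloylation). Acyl transfer may isomerise the Z-alkene to the tiglate, or the phenoxide may attack the oxirane before it is acylated. Fallback for step 12: it sets out from 17 and builds the Z-alkene on the aryl ester instead of transferring it. Neutral DCC coupling of 17 with the known reagent 2-[bis(2,2,2-trifluoroethoxy)phosphoryl]propanoic acid (CH2Cl2, 0 °C, no base, so the phenol is never ionised) should give {(2R)-2-[2-({2-[bis(2,2,2-trifluoroethoxy)phosphoryl]propanoyl}oxy)-4-({[(2R)-2-methylbutanoyl]oxy}methyl)phenyl]oxiran-2-yl}methyl (2R)-2-methylbutanoate F8, as a mixture of epimers at the phosphonate carbon, which is of no consequence. Still–Gennari olefination of F8 with acetaldehyde (KN(SiMe3)2, 18-crown-6, THF, −78 °C) should then form the Z-trisubstituted enoate under kinetic control. The fallback comes back to the route at 18.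

**Further compounds**

F1 | step 7 | tert-butyl{[2-{4-[(tert-butyldimethylsilyloxy)methyl]-2-[(4-methoxybenzyl)oxy]phenyl}prop-2-en-1-yl]oxy}dimethylsilane | COc1ccc(COc2cc(CO[Si](C)(C)C(C)(C)C)ccc2C(=C)CO[Si](C)(C)C(C)(C)C)cc1
F2 | step 7 | 2-{4-(hydroxymethyl)-2-[(4-methoxybenzyl)oxy]phenyl}prop-2-en-1-ol | COc1ccc(COc2cc(CO)ccc2C(=C)CO)cc1
F3 | step 11 | 2-[(tert-butyldimethylsilyl)oxy]-1-{4-[(tert-butyldimethylsilyloxy)methyl]-2-hydroxyphenyl}ethan-1-one | CC(C)(C)[Si](C)(C)OCc1ccc(C(=O)CO[Si](C)(C)C(C)(C)C)c(O)c1
F4 | step 11 | 1-{2-(allyloxy)-4-[(tert-butyldimethylsilyloxy)methyl]phenyl}-2-[(tert-butyldimethylsilyl)oxy]ethan-1-one | C=CCOc1cc(CO[Si](C)(C)C(C)(C)C)ccc1C(=O)CO[Si](C)(C)C(C)(C)C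
F5 | step 11 | {[(2R)-2-{2-(allyloxy)-4-[(tert-butyldimethylsilyloxy)methyl]phenyl}oxiran-2-yl]methoxy}(tert-butyl)dimethylsilane | C=CCOc1cc(CO[Si](C)(C)C(C)(C)C)ccc1[C@]1(CO[Si](C)(C)C(C)(C)C)CO1
F6 | step 11 | {(2S)-2-[2-(allyloxy)-4-(hydroxymethyl)phenyl]oxiran-2-yl}methanol | C=CCOc1cc(CO)ccc1[C@]1(CO)CO1
F7 | step 11 | {(2R)-2-[2-(allyloxy)-4-({[(2R)-2-methylbutanoyl]oxy}methyl)phenyl]oxiran-2-yl}methyl (2R)-2-methylbutanoate | C=CCOc1cc(COC(=O)[C@H](C)CC)ccc1[C@]1(COC(=O)[C@H](C)CC)CO1
F8 | step 12 | {(2R)-2-[2-({2-[bis(2,2,2-trifluoroethoxy)phosphoryl]propanoyl}oxy)-4-({[(2R)-2-methylbutanoyl]oxy}methyl)phenyl]oxiran-2-yl}methyl (2R)-2-methylbutanoate | CC(C(=O)Oc1cc(COC(=O)[C@H](C)CC)ccc1[C@]1(COC(=O)[C@H](C)CC)CO1)P(=O)(OCC(F)(F)F)OCC(F)(F)F
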